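The plan rests on the position of the C6 oxygen. It sits next to the C1–C5 bond shared by the cyclopentane (C1–C5) and the cycloheptenone (C1, C5–C10). C6 is therefore treated as the carbonyl terminus of a semipinacol shift. Breaking C1–C5 and restoring C1–C6 leads back to a decalin that maps onto (S)-Wieland–Miescher ketone. In one operation the key step moves the quaternary C1 from C6 to C5, contracts one six-membered ring, enlarges the other and fixes the trans ring fusion. Its precursor is a cis-decalin carrying a free angular 6β-hydroxyl, an equatorial 5β-mesylate, a silylated 4β-oxygen beside the 4α-isopropyl group, the C8 methyl and a 10β-benzyl ether.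

Key step: step 9

Numbering: the target's atom numbers are kept for all bicyclic compounds. C1 is the quaternary methyl carbon, C2 and C3 are CH2, C4 is the isopropyl carbinol, C5 the fusion CH, C6 the aroyloxy carbon and C7 a CH2. C8 is the methyl-bearing carbon, C9 follows it and C10 is the ketone. In the decalins ring A is C1–C6 and ring B is C1, C6–C10. β is the face of the C1 methyl and α is the opposite face.

Design remark 1: the C8 methyl enters by 1,6-addition to a dienone grown out of the ring A enone. No second enone therefore has to be made beside C10 while the C4 enone is unprotected.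

Design remark 2: C8 and C10 stop being stereocentres in steps 14 and 15, but before that they bias the chair equilibrium of 13.
- The 10β-ether is equatorial in the reactive chair. In the unreactive chair it is axial and syn to the C6 hydroxyl.
- The 8α-methyl is axial in the reactive chair. Its contact with C5 is released as C6 becomes trigonal.

Design remark 3: benzyl at C10 and TBS on the phenol are orthogonal. The benzyl ether is removed while no alkene is present, and the last step needs no base.

Assumption: the 1,6-addition is taken to give the 8α-methyl epimer by axial attack; the 8β epimer would pass through the same steps and converge on the same enone in step 15.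

Step 1
Reactants: 1 (S)-Wieland–Miescher ketone
Product: 2 hydroxy enone (10β-OH, C4 enone intact)
Conditions: NaBH4 (0.3 equiv), EtOH, 0 °C
Reagents that add atoms: none
Why: Chemoselective borohydride reduction: the saturated C10 ketone is more electrophilic than the conjugated C4 carbonyl, and hydride enters from the α face opposite the angular methyl, which sets the equatorial 10β-alcohol.

Step 2
Reactants: 2 hydroxy enone
Product: 3 benzyl ether enone
Conditions: benzyl 2,2,2-trichloroacetimidate, TfOH (cat.), CH2Cl2/cyclohexane, 0 °C → rt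
Reagents that add atoms: benzyl 2,2,2-trichloroacetimidate, N=C(OCc1ccccc1)C(Cl)(Cl)Cl
Why: Acid-catalysed O-benzylation with a trichloroacetimidate works on hindered secondary alcohols and avoids the strong base that would deprotonate the enone, and no stereocentre is touched.

Step 3
Reactants: 3 benzyl ether enone
Product: 4 linear dienone (C4=O, C5=C6, C7=C8)
Conditions: chloranil (1.5 equiv), t-BuOH, reflux
Reagents that add atoms: none
Why: Quinone dehydrogenation of a ring-fused enone, the chloranil reaction that turns steroid 4-en-3-ones into 4,6-dien-3-ones: the thermodynamic C4/C6 dienol gives up hydride from C8, so the linear dienone forms and not the cross-conjugated one.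

Step 4
Reactants: 4 linear dienone; 5 methylmagnesium bromide
Product: 7 methyl enone (8α-methyl; 10β-benzyloxy; C5=C6–C4=O), via deconjugated ketone 6 (not isolated)
Conditions: MeMgBr, CuBr·SMe2 (10 mol %), THF, −40 °C; then 2 M HCl, rt
Reagents that add atoms: methylmagnesium bromide (5), C[Mg]Br
Why: Copper-catalysed 1,6-conjugate addition of a Grignard reagent, as used for 7α-methyl steroids: C6 is fully substituted, so methyl is delivered to the δ-carbon C8, axially and anti to the angular methyl (8α), and acid then returns the double bond of 6 to conjugation.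

Step 5
Reactants: 7 methyl enone; 8 isopropylmagnesium chloride
Product: 9 allylic alcohol (4β-OH, 4α-isopropyl, C5=C6)
Conditions: CeCl3 (anhydrous), i-PrMgCl, THF, −78 → 0 °C
Reagents that add atoms: isopropylmagnesium chloride (8), CC(C)[Mg]Cl
Why: Organocerium 1,2-addition curbs enolisation and β-hydride reduction, conjugate addition is blocked by the fully substituted C6, and pseudoaxial attack on the α face of the enone half-chair, away from the angular methyl, sets the 4β-hydroxy-4α-isopropyl centre.

Step 6
Reactants: 9 allylic alcohol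
Product: 11 cis-decalin 4β;5β;6β-triol, via osmate ester 10 (not isolated)
Conditions: OsO4 (1.1 equiv), TMEDA (1.2 equiv), CH2Cl2, −78 °C → rt; then aq. Na2SO3, THF, reflux
Reagents that add atoms: osmium tetroxide, O=[Os](=O)(=O)=O
Why: Hydrogen-bond-directed syn-dihydroxylation with the OsO4·TMEDA complex: the 4β-hydroxyl, pseudoaxial once isopropyl is pseudoequatorial, binds an oxo ligand and guides osmium to the β face while isopropyl, C10 and the axial 8α-methyl shield the α face, so both new C–O bonds (C5 and C6) are β and the ring fusion becomes cis.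

Step 7
Reactants: 11 triol
Product: 12 diol mesylate (5β-OMs, free 4β- and 6β-OH)
Conditions: MsCl (1.2 equiv), Et3N, CH2Cl2, −20 → 0 °C
Reagents that add atoms: methanesulfonyl chloride, CS(=O)(=O)Cl
Why: Mesylation picks the only secondary hydroxyl because the tertiary C4 and C6 hydroxyls are too hindered at low temperature, and C5 keeps its configuration since only the O–H bond is broken.

Step 8
Reactants: 12 diol mesylate
Product: 13 cis-decalin hydroxy mesylate (4β-OTMS, 5β-OMs, free 6β-OH)
Conditions: TMSOTf (1.05 equiv), 2,6-lutidine, CH2Cl2, −78 °C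
Reagents that add atoms: trimethylsilyl triflate, C[Si](C)(C)OS(=O)(=O)C(F)(F)F
Why: Kinetically controlled silylation with a silyl triflate: the C6 hydroxyl is an angular carbinol next to the quaternary C1, the kind of hydroxyl (compare 5- and 14-hydroxy steroids) that resists silylation, so one equivalent of reagent caps the more open C4 hydroxyl.

Step 9
Reactants: 13 cis-decalin hydroxy mesylate
Product: 15 trans-fused hydroazulen-6-one (4β-OTMS; 10β-OBn; 8α-methyl), via aluminium alkoxide 14 (not isolated)
Conditions: Et3Al (3 equiv), CH2Cl2, −78 → 0 °C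
Reagents that add atoms: none
Why: Et3Al turns the angular C6 hydroxyl into aluminium alkoxide 14 and a further equivalent binds the mesylate, so electron push from O6 and pull at O5 drive a concerted 1,2-shift in which the C1–C6 σ bond, held anti to the equatorial C5–O bond in the chair that keeps isopropyl equatorial, slides onto C5 while C6 becomes the ketone carbon. The closest known reaction type is the organoaluminium-promoted semipinacol rearrangement of 2-hydroxy mesylates, and the same 1,2-shift under basic or solvolytic conditions has long served to turn monosulfonated decalindiols into hydroazulenones. Neither ring closes by cyclisation of a chain: the cyclopentane (C1–C5) results from contraction of ring A through the new C1–C5 bond, and the cycloheptanone (C1, C5–C10) from one-carbon enlargement of ring B, which takes in C5. C5 is set by inversion, since C1 enters at the back of the β C–O bond and leaves 5-H on the α face, trans to the 1β-methyl, and C1 migrates with retention, so the configuration bought with 1 is kept. The step needs C1 to move rather than C7, C3 or isopropyl: C7 and isopropyl are gauche to the leaving group in this chair, the other chair would pair isopropyl with C7, the C1 methyl with the mesylate and the benzyloxy group with the C6 hydroxyl in syn-diaxial contacts, the fully substituted C1 has the higher migratory aptitude, and the TMS cap keeps O4 from pushing C3 across. The non-basic reagent also spares 15 from epimerisation at C5, β-elimination of the C4 silyloxy group and retro-aldol cleavage.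

Step 10
Reactants: 15 hydroazulen-6-one silyl ether
Product: 17 4β;6α-diol, via hydroxy ketone 16 (not isolated)
Conditions: citric acid (cat.), MeOH, rt; evaporate; then Me4NBH(OAc)3, MeCN/AcOH 1:1, −20 °C → rt
Reagents that add atoms: none
Why: Mild methanolysis frees the C4 hydroxyl and the Evans–Saksena reduction then runs through an alkoxy(diacetoxy)borohydride bound to the 4β-oxygen, which hands hydride to the β face of C6 and so sets the 6α-alcohol (1,3-anti diol), while ketones without a bound hydroxyl are left alone by this reagent.

Step 11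
Reactants: 18 4-hydroxybenzoic acid
Product: 20 4-(tert-butyldimethylsilyloxy)benzoic acid, via bis-silyl derivative 19 (not isolated)
Conditions: TBSCl (2.3 equiv), imidazole, DMF, rt; then AcOH/THF/H2O, rt
Reagents that add atoms: tert-butyldimethylsilyl chloride, CC(C)(C)[Si](C)(C)Cl
Why: Exhaustive silylation followed by selective hydrolysis of the far more labile silyl ester is the standard way to an O-silylated hydroxy acid.

Step 12
Reactants: 17 diol; 20 4-(tert-butyldimethylsilyloxy)benzoic acid
Product: 21 6α-aroyl ester (10β-OBn, free 4β-OH)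
Conditions: DCC, DMAP, CH2Cl2, rt → 40 °C
Reagents that add atoms: 4-(tert-butyldimethylsilyloxy)benzoic acid (20), OC(=O)c1ccc(O[Si](C)(C)C(C)(C)C)cc1
Why: Steglich esterification acylates only the secondary 6α-hydroxyl because the tertiary C4 hydroxyl is inert to the acylpyridinium species, and C6 keeps its configuration since the C–O bond is not broken.

Step 13
Reactants: 21 ester benzyl ether
Product: 22 ester alcohol (10β-OH)
Conditions: H2 (1 atm), Pd(OH)2/C, EtOAc, rt
Reagents that add atoms: none
Why: Hydrogenolysis of the benzyl ether under neutral conditions is run at a stage where the molecule holds no alkene, and the aryl ester, aryl silyl ether and tertiary alcohol are untouched.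

Step 14
Reactants: 22 ester alcohol
Product: 23 ester ketone (C10=O)
Conditions: Dess–Martin periodinane, CH2Cl2, rt
Reagents that add atoms: none
Why: Dess–Martin oxidation converts the only secondary alcohol into the ketone under neutral conditions and deliberately erases the C10 stereocentre.

Step 15
Reactants: 23 ester ketone
Product: 25 protected enone (C8=C9–C10=O; 4β-OTMS; aryl OTBS), via silyl enol ether 24 (not isolated)
Conditions: TMSOTf, Et3N, CH2Cl2, 0 °C → rt; then Pd(OAc)2 (1.1 equiv), MeCN, rt → 40 °C
Reagents that add atoms: trimethylsilyl triflate, C[Si](C)(C)OS(=O)(=O)C(F)(F)F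
Why: Saegusa–Ito oxidation: C10 can enolise only towards C9 because C1 is quaternary, so soft enolisation gives a single silyl enol ether (the C4 hydroxyl is silylated in passing), and the palladium enolate loses the C8 hydrogen by β-hydride elimination to give the C8=C9 enone, which erases the C8 stereocentre.

Step 16
Reactants: 25 protected enone
Product: 26 target CNP0210039.1
Conditions: HF·pyridine, pyridine, THF, 0 °C → rt
Reagents that add atoms: none
Why: Fluoride desilylation under slightly acidic conditions removes both silyl groups without base, which matters because the C7 protons are vinylogously acidic and a base could expel the C6 aroyloxy group.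

Compound list
1 | (S)-Wieland–Miescher ketone, (8aS)-8a-methyl-3,4,8,8a-tetrahydronaphthalene-1,6(2H,7H)-dione | O=C1CCCC2=CC(=O)CC[C@]12C | starting material
2 | hydroxy enone, (4aS,5S)-5-hydroxy-4a-methyl-4,4a,5,6,7,8-hexahydronaphthalen-2(3H)-one (10β-OH) | C1C[C@H](O)[C@@]2(C)CCC(=O)C=C2C1 | intermediate
3 | benzyl ether enone (10β-OBn, C4=O, C5=C6) | C1C[C@H](OCc3ccccc3)[C@@]2(C)CCC(=O)C=C2C1 | intermediate
4 | linear dienone (C4=O, C5=C6, C7=C8, 1β-methyl, 10β-OBn) | C1=CC2=CC(=O)CC[C@]2(C)[C@@H](OCc3ccccc3)C1 | intermediate
5 | methylmagnesium bromide | C[Mg]Br | starting material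
6 | deconjugated ketone (C4=O, C6=C7, 8α-methyl, 10β-OBn) | C[C@H]1C[C@H](OCc3ccccc3)[C@@]2(C)CCC(=O)CC2=C1 | intermediate
7 | methyl enone (C4=O, C5=C6, 8α-methyl, 10β-OBn) | C[C@H]1C[C@H](OCc3ccccc3)[C@@]2(C)CCC(=O)C=C2C1 | intermediate
8 | isopropylmagnesium chloride | CC(C)[Mg]Cl | starting material
9 | allylic alcohol (4β-OH, 4α-isopropyl, C5=C6, 8α-methyl, 10β-OBn) | C[C@H]1C[C@H](OCc3ccccc3)[C@@]2(C)CC[C@@](O)(C(C)C)C=C2C1 | intermediate
10 | osmate ester: cyclic 5β,6β-dioxo-osmate (hexavalent osmium) of 9 as its TMEDA chelate | C[C@H]1C[C@H](OCc4ccccc4)[C@@]2(C)CC[C@@](O)(C(C)C)[C@H](O[Os]3(=O)=O)[C@@]2(O3)C1.CN(C)CCN(C)C | intermediate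
11 | cis-decalin triol (4β,5β,6β-OH, 4α-isopropyl, 8α-methyl, 10β-OBn) | C[C@H]1C[C@H](OCc3ccccc3)[C@@]2(C)CC[C@@](O)(C(C)C)[C@H](O)[C@@]2(O)C1 | intermediate
12 | diol mesylate (5β-OMs, 4β- and 6β-OH) | C[C@H]1C[C@H](OCc3ccccc3)[C@@]2(C)CC[C@@](O)(C(C)C)[C@H](OS(C)(=O)=O)[C@@]2(O)C1 | intermediate
13 | cis-decalin hydroxy mesylate, key-step precursor (6β-OH, 5β-OMs, 4β-OTMS, 4α-isopropyl, 8α-methyl, 10β-OBn) | C[C@H]1C[C@H](OCc3ccccc3)[C@@]2(C)CC[C@@](O[Si](C)(C)C)(C(C)C)[C@H](OS(C)(=O)=O)[C@@]2(O)C1 | intermediate
14 | diethylaluminium C6 alkoxide of 13 | C[C@H]1C[C@H](OCc3ccccc3)[C@@]2(C)CC[C@@](O[Si](C)(C)C)(C(C)C)[C@H](OS(C)(=O)=O)[C@@]2(O[Al](CC)CC)C1 | intermediate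
15 | trans-fused hydroazulen-6-one, key-step product (1β-methyl, 5α-H, 4β-OTMS, 4α-isopropyl, 8α-methyl, 10β-OBn) | C[C@H]1C[C@H](OCc3ccccc3)[C@@]2(C)CC[C@@](O[Si](C)(C)C)(C(C)C)[C@@H]2C(=O)C1 | intermediate
16 | hydroxy ketone (4β-OH, C6=O) | C[C@H]1C[C@H](OCc3ccccc3)[C@@]2(C)CC[C@@](O)(C(C)C)[C@@H]2C(=O)C1 | intermediate
17 | diol (4β-OH, 6α-OH, 10β-OBn) | C[C@H]1C[C@H](OCc3ccccc3)[C@@]2(C)CC[C@@](O)(C(C)C)[C@@H]2[C@@H](O)C1 | intermediate
18 | 4-hydroxybenzoic acid | OC(=O)c1ccc(O)cc1 | starting material
19 | tert-butyldimethylsilyl 4-(tert-butyldimethylsilyloxy)benzoate | CC(C)(C)[Si](C)(C)OC(=O)c1ccc(O[Si](C)(C)C(C)(C)C)cc1 | intermediate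
20 | 4-(tert-butyldimethylsilyloxy)benzoic acid | OC(=O)c1ccc(O[Si](C)(C)C(C)(C)C)cc1 | intermediate
21 | 6α-[4-(TBSO)benzoyloxy] ester, 10β-OBn, 4β-OH | C[C@H]1C[C@H](OCc3ccccc3)[C@@]2(C)CC[C@@](O)(C(C)C)[C@@H]2[C@@H](OC(=O)c3ccc(O[Si](C)(C)C(C)(C)C)cc3)C1 | intermediate
22 | ester alcohol (10β-OH) | C[C@H]1C[C@H](O)[C@@]2(C)CC[C@@](O)(C(C)C)[C@@H]2[C@@H](OC(=O)c3ccc(O[Si](C)(C)C(C)(C)C)cc3)C1 | intermediate
23 | ester ketone (C10=O, 8α-methyl) | C[C@H]1CC(=O)[C@@]2(C)CC[C@@](O)(C(C)C)[C@@H]2[C@@H](OC(=O)c3ccc(O[Si](C)(C)C(C)(C)C)cc3)C1 | intermediate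
24 | C9=C10 trimethylsilyl enol ether, 4β-OTMS | C[C@H]1C=C(O[Si](C)(C)C)[C@@]2(C)CC[C@@](O[Si](C)(C)C)(C(C)C)[C@@H]2[C@@H](OC(=O)c3ccc(O[Si](C)(C)C(C)(C)C)cc3)C1 | intermediate
25 | protected enone (C8=C9–C10=O, 4β-OTMS, aryl OTBS) | CC1=CC(=O)[C@@]2(C)CC[C@@](O[Si](C)(C)C)(C(C)C)[C@@H]2[C@@H](OC(=O)c3ccc(O[Si](C)(C)C(C)(C)C)cc3)C1 | intermediate
26 | CNP0210039.1 (1β-methyl, 4β-OH, 4α-isopropyl, 5α-H, 6α-(4-hydroxybenzoyloxy), C8=C9–C10=O) | CC1=CC(=O)[C@@]2(C)CC[C@@](O)(C(C)C)[C@@H]2[C@@H](OC(=O)c2ccc(O)cc2)C1 | target

Total step count: 16. Longest linear sequence: 15 (steps 1–10 and 12–16, from 1 to 26).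

Steps most likely to fail

Step 9. Three things may go wrong: slow ionisation of the hindered secondary mesylate, migration of C7 out of the minor chair, or transfer of ethyl or hydride from aluminium to the new ketone. The fallback builds the same C1–C5 bond in an anionic, stepwise way and sets out from 13. Hydrogenolysis (H2, Pd(OH)2/C) should give the 10β-alcohol F1, and Dess–Martin oxidation the β-hydroxy ketone F2. With KOt-Bu in THF at low temperature the C6 alkoxide should undergo retro-aldol cleavage of C1–C6. The C1 enolate so formed should then displace the mesylate, now α to a ketone, in a 5-exo-tet alkylation with inversion at C5. The short tether should allow closure only on the face that C6 has left, giving the 6,10-diketone F3. Methanolysis of the silyl ether should give the hydroxy diketone F4. Evans–Saksena reduction touches only the ketone β to the C4 hydroxyl and should give the keto diol F5. Steglich esterification with 20 comes back to the route at 23.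

Step 6. Osmylation of an alkene flanked by two fully substituted carbons may be slow, and β-face delivery may erode. The fallback sets out from 9. Vanadium-catalysed epoxidation (VO(acac)2, t-BuOOH) is tied to the 4β-hydroxyl through the metal alkoxide and tolerates hindered alkenes, so it should give the 5β,6β-epoxy alcohol F6. Halide-catalysed insertion of CO2 (Bu4NBr, ZnBr2, CO2 pressure, heat) follows. Bromide opens the oxirane at C5 from the α face (diaxial opening), and the C6 carbonate then displaces the bromide. This double inversion keeps both oxygens β and should give the cis cyclic carbonate F7. Methanolysis (K2CO3, MeOH) comes back to the route at 11.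

Step 5. α-Face selectivity may be incomplete, and the secondary Grignard reagent may reduce or enolise the enone. The fallback sets out from 7 and installs the side chain in two stages. The flat isopropenyl nucleophile (isopropenylmagnesium bromide, CeCl3) has no transferable β-hydrogen and a stronger preference for pseudoaxial attack, and should give the isopropenyl carbinol F8. Hydrogenation with H2 and RhCl(PPh3)3 should saturate only the 1,1-disubstituted alkene. The hindered C5=C6 bond and the benzyl ether stay in place, and the material comes back to the route at 9.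

Further compounds
F1 | step 9 | 10β-alcohol from hydrogenolysis of 13 | C[C@H]1C[C@H](O)[C@@]2(C)CC[C@@](O[Si](C)(C)C)(C(C)C)[C@H](OS(C)(=O)=O)[C@@]2(O)C1
F2 | step 9 | β-hydroxy ketone (C10=O, 6β-OH, 5β-OMs, 4β-OTMS) | C[C@H]1CC(=O)[C@@]2(C)CC[C@@](O[Si](C)(C)C)(C(C)C)[C@H](OS(C)(=O)=O)[C@@]2(O)C1
F3 | step 9 | trans-fused hydroazulene-6,10-dione, 4β-OTMS | C[C@H]1CC(=O)[C@@]2(C)CC[C@@](O[Si](C)(C)C)(C(C)C)[C@@H]2C(=O)C1
F4 | step 9 | hydroxy diketone (4β-OH, C6=O, C10=O) | C[C@H]1CC(=O)[C@@]2(C)CC[C@@](O)(C(C)C)[C@@H]2C(=O)C1
F5 | step 9 | keto diol (4β-OH, 6α-OH, C10=O) | C[C@H]1CC(=O)[C@@]2(C)CC[C@@](O)(C(C)C)[C@@H]2[C@@H](O)C1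
F6 | step 6 | 5β,6β-epoxy alcohol (4β-OH, 4α-isopropyl) | C[C@H]1C[C@H](OCc4ccccc4)[C@@]2(C)CC[C@@](O)(C(C)C)[C@H](O3)[C@@]23C1
F7 | step 6 | 5β,6β-cyclic carbonate (4β-OH) | C[C@H]1C[C@H](OCc4ccccc4)[C@@]2(C)CC[C@@](O)(C(C)C)[C@H](OC3=O)[C@@]2(O3)C1
F8 | step 5 | isopropenyl carbinol (4β-OH, 4α-isopropenyl, C5=C6) | C[C@H]1C[C@H](OCc3ccccc3)[C@@]2(C)CC[C@@](O)(C(C)=C)C=C2C1
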